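**Strategy.** Ring A is a hexasubstituted phloroglucinol whose three oxygen atoms (on C5, C7 and C8a) need different masks if the methyl group is to end up on C8 and the prenyl group on C6. The plan therefore disconnects ring A completely, to a 3-ethoxy-4-prenylcyclobutenone and the triisopropylsilyl ynol ether of propyne. One thermal cascade (cyclobutenone opening to a vinylketene, [2+2] with the ynol ether, second opening, 6π-electrocyclisation) forms C7–C8, C4a–C8a and C6–C7 and gives the arene with C7–OH free, C8a–O silylated, C5–O ethylated and C4a–H as the only open carbon. Ring C is then built on C4a/C8a as a chromone, and an asymmetric conjugate arylation sets C2.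

Key step: step 4

Remark 1: the ynol ether is made from propyne, because one-carbon homologation of a propionate ester would place an ethyl, not a methyl, group on the alkyne and hence on C8.
Remark 2: the stereocentre of the target SMILES is read as (2S); 5-methylhex-4-enoic acid, ethoxyacetylene (solution in hexanes), propyne and 4-(methoxymethoxy)phenylboronic acid are taken as purchasable.

**Step 1**
Reactants: 1 5-methylhex-4-enoic acid
Product: 2 5-methylhex-4-enoyl chloride
Conditions: (COCl)2, DMF (cat.), CH2Cl2, 0 °C → rt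
Reagents that add atoms: oxalyl chloride, O=C(Cl)C(=O)Cl
Why: Acid chloride formation through the Vilsmeier-type chloroiminium intermediate is mild enough to leave the trisubstituted alkene untouched.

**Step 2**
Reactants: 2 5-methylhex-4-enoyl chloride; 3 ethoxyacetylene
Product: 5 3-ethoxy-4-(3-methylbut-2-enyl)cyclobut-2-en-1-one (racemic), via prenylketene 4 (not isolated)
Conditions: Et3N, 3 (3 equiv), Et2O, slow addition of 2, 0 °C → rt
Reagents that add atoms: none
Why: Dehydrochlorination gives the ketene, which is trapped in situ by the ynol ether in a ketene–alkyne [2+2] cycloaddition in which the terminal alkyne carbon bonds to the ketene carbonyl carbon; this is the classical route to 4-substituted 3-ethoxycyclobutenones, and the racemic C4 centre is destroyed in step 4.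

**Step 3**
Reactants: 6 propyne
Product: 9 triisopropyl(prop-1-ynyloxy)silane, via prop-1-ynyllithium 7 (not isolated), via lithium prop-1-yn-1-olate 8 (not isolated)
Conditions: n-BuLi, THF, −78 °C; t-BuOOLi (from t-BuOOH and LiN(SiMe3)2), −78 → 0 °C; i-Pr3SiOTf, −78 °C → rt
Reagents that add atoms: tert-butyl hydroperoxide, CC(C)(C)OO; triisopropylsilyl trifluoromethanesulfonate, CC(C)[Si](C(C)C)(C(C)C)OS(=O)(=O)C(F)(F)F
Why: The lithium acetylide is oxidised at carbon by the electrophilic oxygen of the lithium peroxide to the ynolate, which the bulky silyl triflate traps on oxygen to give the stable silyl ynol ether (acetylide oxidation followed by O-silylation).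

**Step 4**
Reactants: 5 3-ethoxy-4-(3-methylbut-2-enyl)cyclobut-2-en-1-one; 9 triisopropyl(prop-1-ynyloxy)silane
Product: 14 5-ethoxy-2-methyl-6-(3-methylbut-2-enyl)-3-(triisopropylsilyloxy)phenol, via vinylketene 10 (not isolated), via 4-vinylcyclobutenone 11 (not isolated), via dienylketene 12 (not isolated), via cyclohexa-2,4-dienone 13 (not isolated)
Conditions: 9 (1.5 equiv), toluene, 80 → 120 °C, sealed tube
Reagents that add atoms: none
Why: At 80–120 °C cyclobutenone 5 should undergo conrotatory 4π ring opening (C1–C4 cleavage, prenyl turning outward) to vinylketene 10; the electron-rich, methyl-bearing carbon of ynol ether 9 adds to the ketene carbonyl carbon and the [2+2] adduct 11 results, with the new bonds C7–C8 and C4a–C8a. A second 4π opening gives dienylketene 12, and thermal disrotatory 6π-electrocyclisation forms C6–C7 and closes ring A as cyclohexadienone 13, which tautomerises to phenol 14. The closest known reaction type is the Danheiser benzannulation of cyclobutenones with siloxyalkynes, here with a vinylogous-ester cyclobutenone as the less usual partner. No stereocentre is formed. The selectivity needed is the orientation of the ketene–alkyne [2+2]; it is secured by the polarisation of the silyl ynol ether, which puts the methyl group between the new hydroxyl and the silyloxy group. Because the oxygen on C7 stems from the ketene, that on C8a from the ynol ether and that on C5 from the ethoxy group of 5, the product carries one free, one silylated and one ethylated oxygen and a single ring hydrogen at C4a.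

**Step 5**
Reactants: 14 5-ethoxy-2-methyl-6-(3-methylbut-2-enyl)-3-(triisopropylsilyloxy)phenol
Product: 15 [3-ethoxy-5-(methoxymethoxy)-6-methyl-4-(3-methylbut-2-enyl)phenoxy]triisopropylsilane
Conditions: NaH, MeOCH2Cl, THF/DMF, 0 °C → rt
Reagents that add atoms: chloromethyl methyl ether, COCCl
Why: Williamson-type O-alkylation of the only free hydroxyl (C7–OH) protects it as an acetal that survives fluoride, Grignard and rhodium chemistry, while the aryl silyl ether and the alkene are inert.

**Step 6**
Reactants: 15 [3-ethoxy-5-(methoxymethoxy)-6-methyl-4-(3-methylbut-2-enyl)phenoxy]triisopropylsilane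
Product: 16 5-ethoxy-3-(methoxymethoxy)-2-methyl-4-(3-methylbut-2-enyl)phenol
Conditions: n-Bu4NF, THF, 0 °C
Reagents that add atoms: none
Why: Fluoride cleaves the aryl O–Si bond selectively and unmasks C8a–OH, the future O1, while the C7 acetal and the C5 ethyl ether stay in place.

**Step 7**
Reactants: 16 5-ethoxy-3-(methoxymethoxy)-2-methyl-4-(3-methylbut-2-enyl)phenol
Product: 17 6-ethoxy-2-hydroxy-4-(methoxymethoxy)-3-methyl-5-(3-methylbut-2-enyl)benzaldehyde
Conditions: MgCl2, Et3N, (CH2O)n, MeCN, reflux
Reagents that add atoms: paraformaldehyde (formaldehyde units), C=O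
Why: In the Casnati–Skattebøl ortho-formylation the magnesium phenoxide delivers formaldehyde to the only free ring carbon (C4a, ortho to C8a–OH) and a second formaldehyde oxidises the benzylic alkoxide by hydride transfer; the non-acidic medium spares the prenyl and acetal groups.

**Step 8**
Reactants: 17 6-ethoxy-2-hydroxy-4-(methoxymethoxy)-3-methyl-5-(3-methylbut-2-enyl)benzaldehyde
Product: 18 3-ethoxy-2-(1-hydroxyprop-2-yn-1-yl)-5-(methoxymethoxy)-6-methyl-4-(3-methylbut-2-enyl)phenol (racemic, used crude)
Conditions: HC≡CMgBr (3 equiv), THF, 0 °C → rt; aq. NH4Cl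
Reagents that add atoms: ethynylmagnesium bromide, C#C[Mg]Br
Why: After deprotonation of the phenol the Grignard reagent adds 1,2 to the magnesium-chelated aldehyde; the racemic carbinol centre is removed by oxidation in the next step.

**Step 9**
Reactants: 18 3-ethoxy-2-(1-hydroxyprop-2-yn-1-yl)-5-(methoxymethoxy)-6-methyl-4-(3-methylbut-2-enyl)phenol
Product: 21 5-ethoxy-7-(methoxymethoxy)-8-methyl-6-(3-methylbut-2-enyl)-4H-chromen-4-one, via ynone 19 (not isolated), via enaminone 20 (not isolated)
Conditions: MnO2, CH2Cl2, rt; filter; Et2NH, EtOH, rt; then AcOH, 50 °C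
Reagents that add atoms: none
Why: MnO2 oxidises the benzylic propargylic alcohol to the ynone, the amine adds conjugately to give the enaminone, and the ortho hydroxyl closes ring C by 6-endo addition–elimination with loss of the amine (the enaminone route to chromones).

**Step 10**
Reactants: 21 5-ethoxy-7-(methoxymethoxy)-8-methyl-6-(3-methylbut-2-enyl)-4H-chromen-4-one; 22 4-(methoxymethoxy)phenylboronic acid
Product: 23 (2S)-5-ethoxy-7-(methoxymethoxy)-2-[4-(methoxymethoxy)phenyl]-8-methyl-6-(3-methylbut-2-enyl)-2,3-dihydro-4H-chromen-4-one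
Conditions: [Rh(OH)(cod)]2 (cat.), (S)-MeO-F12-BIPHEP [(S)-2,2'-bis(bis(3,4,5-trifluorophenyl)phosphino)-6,6'-dimethoxybiphenyl], toluene/H2O, 50 °C, no added base
Reagents that add atoms: none
Why: The rhodium-catalysed asymmetric 1,4-addition of an arylboronic acid (Hayashi–Miyaura reaction, established for chromones with electron-poor biaryl bisphosphines) forms the C2–aryl bond; the (S)-ligand is expected, by the facial sense these ligands show with cyclic enones, to deliver the aryl group to the face that gives (2S), and base-free conditions protect the flavanone from retro-oxa-Michael opening.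

**Step 11**
Reactants: 23 (2S)-5-ethoxy-7-(methoxymethoxy)-2-[4-(methoxymethoxy)phenyl]-8-methyl-6-(3-methylbut-2-enyl)-2,3-dihydro-4H-chromen-4-one
Product: 24 (2S)-5-ethoxy-7-hydroxy-2-(4-hydroxyphenyl)-8-methyl-6-(3-methylbut-2-enyl)-2,3-dihydro-4H-chromen-4-one
Conditions: 3 M aq. HCl/MeOH, 40 °C
Reagents that add atoms: none
Why: Acid-catalysed acetal exchange with methanol removes both methoxymethyl groups under the dilute-acid conditions commonly applied to prenylated flavanones, which should neither cyclise the prenyl group nor open ring C.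

**Step 12**
Reactants: 24 (2S)-5-ethoxy-7-hydroxy-2-(4-hydroxyphenyl)-8-methyl-6-(3-methylbut-2-enyl)-2,3-dihydro-4H-chromen-4-one
Product: 25 (2S)-5,7-dihydroxy-2-(4-hydroxyphenyl)-8-methyl-6-(3-methylbut-2-enyl)-2,3-dihydro-4H-chromen-4-one (target)
Conditions: BCl3 (1 M in CH2Cl2), CH2Cl2, −78 → −10 °C; aq. NaHCO3
Reagents that add atoms: none
Why: BCl3 ties the C4 carbonyl and the peri C5 ether oxygen into a six-membered chelate and chloride removes the ethyl group (chelation-controlled dealkylation of an ortho-alkoxy aryl ketone), so only this ether is cleaved, and the low temperature should protect the prenyl group and the C2 centre.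

**Compound list**
1 | 5-methylhex-4-enoic acid | CC(C)=CCCC(=O)O | starting material
2 | 5-methylhex-4-enoyl chloride | CC(C)=CCCC(=O)Cl | intermediate
3 | ethoxyacetylene (ethoxyethyne) | CCOC#C | starting material
4 | prenylketene (5-methylhexa-1,4-dien-1-one) | CC(C)=CCC=C=O | intermediate (not isolated)
5 | 3-ethoxy-4-(3-methylbut-2-enyl)cyclobut-2-en-1-one (racemic) | O=C1C=C(OCC)C1CC=C(C)C | intermediate
6 | propyne | CC#C | starting material
7 | prop-1-ynyllithium | CC#C[Li] | intermediate (not isolated)
8 | lithium prop-1-yn-1-olate | CC#C[O-].[Li+] | intermediate (not isolated)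
9 | triisopropyl(prop-1-ynyloxy)silane | CC#CO[Si](C(C)C)(C(C)C)C(C)C | intermediate
10 | (3Z)-3-ethoxy-7-methylocta-1,3,6-trien-1-one (vinylketene) | O=C=C/C(OCC)=C/CC=C(C)C | intermediate (not isolated)
11 | 4-[(1Z)-1-ethoxy-5-methylhexa-1,4-dien-1-yl]-2-methyl-3-(triisopropylsilyloxy)cyclobut-2-en-1-one (racemic) | O=C1C(C)=C(O[Si](C(C)C)(C(C)C)C(C)C)C1/C(OCC)=C/CC=C(C)C | intermediate (not isolated)
12 | (3E,5Z)-5-ethoxy-2,9-dimethyl-3-(triisopropylsilyloxy)deca-1,3,5,8-tetraen-1-one (dienylketene) | O=C=C(C)/C(O[Si](C(C)C)(C(C)C)C(C)C)=C\C(OCC)=C\CC=C(C)C | intermediate (not isolated)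
13 | 5-ethoxy-2-methyl-6-(3-methylbut-2-enyl)-3-(triisopropylsilyloxy)cyclohexa-2,4-dien-1-one (racemic) | O=C1C(C)=C(O[Si](C(C)C)(C(C)C)C(C)C)C=C(OCC)C1CC=C(C)C | intermediate (not isolated)
14 | 5-ethoxy-2-methyl-6-(3-methylbut-2-enyl)-3-(triisopropylsilyloxy)phenol | Cc1c(O)c(CC=C(C)C)c(OCC)cc1O[Si](C(C)C)(C(C)C)C(C)C | intermediate
15 | [3-ethoxy-5-(methoxymethoxy)-6-methyl-4-(3-methylbut-2-enyl)phenoxy]triisopropylsilane | Cc1c(OCOC)c(CC=C(C)C)c(OCC)cc1O[Si](C(C)C)(C(C)C)C(C)C | intermediate
16 | 5-ethoxy-3-(methoxymethoxy)-2-methyl-4-(3-methylbut-2-enyl)phenol | Cc1c(O)cc(OCC)c(CC=C(C)C)c1OCOC | intermediate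
17 | 6-ethoxy-2-hydroxy-4-(methoxymethoxy)-3-methyl-5-(3-methylbut-2-enyl)benzaldehyde | O=Cc1c(O)c(C)c(OCOC)c(CC=C(C)C)c1OCC | intermediate
18 | 3-ethoxy-2-(1-hydroxyprop-2-yn-1-yl)-5-(methoxymethoxy)-6-methyl-4-(3-methylbut-2-enyl)phenol (racemic) | C#CC(O)c1c(O)c(C)c(OCOC)c(CC=C(C)C)c1OCC | intermediate
19 | 1-[6-ethoxy-2-hydroxy-4-(methoxymethoxy)-3-methyl-5-(3-methylbut-2-enyl)phenyl]prop-2-yn-1-one | C#CC(=O)c1c(O)c(C)c(OCOC)c(CC=C(C)C)c1OCC | intermediate (not isolated)
20 | (2E)-3-(diethylamino)-1-[6-ethoxy-2-hydroxy-4-(methoxymethoxy)-3-methyl-5-(3-methylbut-2-enyl)phenyl]prop-2-en-1-one | CCN(CC)/C=C/C(=O)c1c(O)c(C)c(OCOC)c(CC=C(C)C)c1OCC | intermediate (not isolated)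
21 | 5-ethoxy-7-(methoxymethoxy)-8-methyl-6-(3-methylbut-2-enyl)-4H-chromen-4-one | O=c1ccoc2c(C)c(OCOC)c(CC=C(C)C)c(OCC)c12 | intermediate
22 | 4-(methoxymethoxy)phenylboronic acid | COCOc1ccc(B(O)O)cc1 | starting material
23 | (2S)-5-ethoxy-7-(methoxymethoxy)-2-[4-(methoxymethoxy)phenyl]-8-methyl-6-(3-methylbut-2-enyl)-2,3-dihydro-4H-chromen-4-one | CC(C)=CCc1c(OCOC)c(C)c2c(c1OCC)C(=O)C[C@@H](c1ccc(OCOC)cc1)O2 | intermediate
24 | (2S)-5-ethoxy-7-hydroxy-2-(4-hydroxyphenyl)-8-methyl-6-(3-methylbut-2-enyl)-2,3-dihydro-4H-chromen-4-one | CC(C)=CCc1c(O)c(C)c2c(c1OCC)C(=O)C[C@@H](c1ccc(O)cc1)O2 | intermediate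
25 | (2S)-5,7-dihydroxy-2-(4-hydroxyphenyl)-8-methyl-6-(3-methylbut-2-enyl)-2,3-dihydro-4H-chromen-4-one | CC(C)=CCc1c(O)c(C)c2c(c1O)C(=O)C[C@@H](c1ccc(O)cc1)O2 | target

**Step count.** Total: 12 steps. Longest linear sequence: 11 steps (steps 1, 2 and 4–12; step 3 is the one-step side branch).

**Steps most likely to fail**

1. Step 4. The donor-stabilised cyclobutenone may open only sluggishly, and the vinylketene may then be lost to acylation of the phenolic product or to oligomerisation. The fallback makes the same vinylketene at room temperature without a cyclobutenone; it sets out from siloxyalkyne 9 and returns to the route at phenol 14. The dianion of ethyl acetoacetate (NaH, then n-BuLi) is γ-alkylated with prenyl bromide to ethyl 7-methyl-3-oxooct-6-enoate F1. Triethyl orthoformate in EtOH with catalytic acid converts it into ethyl (2E)-3-ethoxy-7-methylocta-2,6-dienoate F2. Saponification gives (2E)-3-ethoxy-7-methylocta-2,6-dienoic acid F3, and oxalyl chloride on its potassium salt gives (2E)-3-ethoxy-7-methylocta-2,6-dienoyl chloride F4. Et3N in the presence of 9 effects 1,4-dehydrochlorination to 10, which is trapped as 11, and brief warming carries 11 on to 14. Vinylketene generation from enoyl chlorides, its [2+2] trapping by ynol ethers and the rearrangement of 4-vinylcyclobutenones to phenols are all known.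

2. Step 12. Acid released during the boron-mediated dealkylation may add to the prenyl group or cyclise it onto the flanking C5/C7 hydroxyls, and Lewis-acid-assisted opening of ring C may erode the configuration at C2. The fallback moves the de-ethylation in front of the stereocentre-forming step and replaces the Lewis acid by a nucleophilic, chelation-assisted cleavage; it sets out from chromone 21 and returns at target 25. LiCl in DMF at about 150 °C removes the peri ethyl group to give 5-hydroxy-7-(methoxymethoxy)-8-methyl-6-(3-methylbut-2-enyl)-4H-chromen-4-one F5. NaH and MeOCH2Cl give 5,7-bis(methoxymethoxy)-8-methyl-6-(3-methylbut-2-enyl)-4H-chromen-4-one F6. The rhodium-catalysed arylation of step 10 with 22 gives (2S)-5,7-bis(methoxymethoxy)-2-[4-(methoxymethoxy)phenyl]-8-methyl-6-(3-methylbut-2-enyl)-2,3-dihydro-4H-chromen-4-one F7. The HCl/MeOH treatment of step 11 then frees all three hydroxyls at once.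

3. Step 10. Aryl transfer to the electron-rich, peri-substituted chromone may be slow, or the facial selectivity may be insufficient. The fallback separates bond formation from stereocontrol; it sets out from chromone 21 and returns at flavanone 23. Copper-catalysed conjugate addition of 4-(methoxymethoxy)phenylmagnesium bromide (CuBr·SMe2, THF, −40 °C) gives racemic 5-ethoxy-7-(methoxymethoxy)-2-[4-(methoxymethoxy)phenyl]-8-methyl-6-(3-methylbut-2-enyl)-2,3-dihydro-4H-chromen-4-one F8. Kinetic resolution by Noyori-type asymmetric transfer hydrogenation (RuCl(p-cymene)[(R,R)-TsDPEN], HCO2H/Et3N; the catalyst enantiomer expected to consume the (2R)-ketone) should reduce that enantiomer to (2R,4R)-5-ethoxy-7-(methoxymethoxy)-2-[4-(methoxymethoxy)phenyl]-8-methyl-6-(3-methylbut-2-enyl)-3,4-dihydro-2H-chromen-4-ol F9. Unreacted (2S)-23 is then separated by chromatography.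

**Further compounds**
F1 | step 4 | ethyl 7-methyl-3-oxooct-6-enoate | CCOC(=O)CC(=O)CCC=C(C)C
F2 | step 4 | ethyl (2E)-3-ethoxy-7-methylocta-2,6-dienoate | CCOC(=O)/C=C(/OCC)CCC=C(C)C
F3 | step 4 | (2E)-3-ethoxy-7-methylocta-2,6-dienoic acid | OC(=O)/C=C(/OCC)CCC=C(C)C
F4 | step 4 | (2E)-3-ethoxy-7-methylocta-2,6-dienoyl chloride | ClC(=O)/C=C(/OCC)CCC=C(C)C
F5 | step 12 | 5-hydroxy-7-(methoxymethoxy)-8-methyl-6-(3-methylbut-2-enyl)-4H-chromen-4-one | O=c1ccoc2c(C)c(OCOC)c(CC=C(C)C)c(O)c12
F6 | step 12 | 5,7-bis(methoxymethoxy)-8-methyl-6-(3-methylbut-2-enyl)-4H-chromen-4-one | O=c1ccoc2c(C)c(OCOC)c(CC=C(C)C)c(OCOC)c12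
F7 | step 12 | (2S)-5,7-bis(methoxymethoxy)-2-[4-(methoxymethoxy)phenyl]-8-methyl-6-(3-methylbut-2-enyl)-2,3-dihydro-4H-chromen-4-one | CC(C)=CCc1c(OCOC)c(C)c2c(c1OCOC)C(=O)C[C@@H](c1ccc(OCOC)cc1)O2
F8 | step 10 | racemic 5-ethoxy-7-(methoxymethoxy)-2-[4-(methoxymethoxy)phenyl]-8-methyl-6-(3-methylbut-2-enyl)-2,3-dihydro-4H-chromen-4-one | CC(C)=CCc1c(OCOC)c(C)c2c(c1OCC)C(=O)CC(c1ccc(OCOC)cc1)O2
F9 | step 10 | (2R,4R)-5-ethoxy-7-(methoxymethoxy)-2-[4-(methoxymethoxy)phenyl]-8-methyl-6-(3-methylbut-2-enyl)-3,4-dihydro-2H-chromen-4-ol | CC(C)=CCc1c(OCOC)c(C)c2c(c1OCC)[C@H](O)C[C@H](c1ccc(OCOC)cc1)O2
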